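## Analysis of the target

Selaginellin A (20) has no fused rings. A central benzene (ring A) carries four contiguous substituents: a methyl group on C1, a 4-hydroxyphenyl group (ring B) on C4, a diarylmethylidene unit on C5, and an arylethynyl group on C6 that ends in a second 4-hydroxyphenyl ring (ring C). The exocyclic carbon on C5 (the methide carbon) bears a phenyl group (ring E) and is doubly bonded to a cyclohexa-2,5-dienone (ring D), so the molecule is a para-quinone methide of the fuchsone type. There is no stereocenter, and because ring D is symmetrical the methide double bond has no E/Z isomers; chirality appears only in intermediates in which the methide carbon is sp3. The sensitive functions are the quinone methide (a 1,6-acceptor that is in equilibrium with a triaryl cation under acid), the two free phenols, and the electron-rich diarylalkyne that sits ortho to this cation-prone carbon. The difficulty is crowding. C5 and C6 are both flanked on each side, the methide carbon must receive three different aryl groups, and a cation on it can be diverted by ring B (fluorene closure) or by the neighboring alkyne. The strategy rests on the ortho relationship of the methide carbon on C5 and the first alkyne carbon on C6. A diarylated carbon and a one-carbon unit on adjacent ring positions, bridged by oxygen, make up a 3,3-diarylphthalide, the skeleton that a 2-aroylbenzoic acid and a phenol give in a phenolphthalein-type condensation.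

## Retrosynthetic reasoning

20 to 19. The quinone methide is the dehydrated and demethylated form of a triaryl carbinol with a para-methoxy group on ring D. Two O–methyl bonds and the carbinol C–O bond are restored in the retron. This keeps the electrophilic methide masked as an sp3 carbinol carbon until the last operation, so no earlier step has to tolerate a 1,6-acceptor. The forward step has to cleave both aryl methyl ethers and ionize the carbinol without letting the cation react with ring B or the alkyne.

19 to 17 and 18. The bond between the alkyne terminus and ring C is cut. It is the unhindered end of the alkyne, whereas the ring A–alkyne bond lies between two ortho substituents and would be a poor coupling site. The cut releases ring C as the simple aryl iodide 18 and leaves the terminal alkyne 17.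

17 to 15 and 14. The terminal alkyne carbon is removed in a one-carbon homologation retron. The ring-bound alkyne carbon then becomes the aldehyde carbon of 16, which is the open form of lactol 15, and one oxidation level higher the carbonyl carbon of lactone 14. Alkyne carbon and carbinol oxygen are thereby tied into one five-membered ring, so the alkyne does not exist during any cationic chemistry. The forward steps need a partial reduction that stops at the lactol and a homologation that works on the ring-opened aldehyde.

14 to 13. The O–methyl bond on ring D is cut. The cap is needed because a free para-hydroxyl on this ring could push out the benzylic oxygen under the hydride and base conditions that follow, which would form the quinone methide too early.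

13 to 10 and 11 (the key disconnection). The bond between C3 of the phthalide (the future methide carbon) and the para carbon of ring D is cut together with the lactone C–O bond. This gives the keto acid 10 and phenol 11. The cut is made here because ring D is the only aryl group on the methide carbon that is electron-rich enough to enter as a nucleophile, and the carbon it attacks is a stabilized cation that forms from 10 on its own in acid. The forward reaction has to form a quaternary carbon next to ring B, with para selectivity on 11 and without intramolecular capture.

10 to 8. The keto acid is traced to the 3-phenylphthalide 8, one oxidation level lower at the benzylic carbon. The reason is practical: the carboxyl carbon is best introduced through an aryllithium, and that cannot coexist with a ketone. The forward step is an opening of the lactone and oxidation of the secondary benzylic alcohol.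

8 to 6 and 7. The ring A–ring B bond at C4 is cut to the aryl chloride 6 and the boronic acid 7. The chloride is placed there from the start because it also serves to acidify the neighboring C–H in the first step.

6 to 4. The bond between ring A and the lactone carbonyl carbon is cut, back to the aryl bromide 4. The forward step is a bromine–lithium exchange and carboxylation, which must leave the chloride untouched, followed by lactonization.

4 to 1 and 2. The bond between ring A and the carbinol carbon is cut. In 1 the ring position between bromine and chlorine is the most acidic, so deprotonation puts the nucleophile exactly on the future C5, and aldehyde 2 brings ring E. Methyl, bromine and chlorine of 1 already mark C1, C6 and C4 of ring A.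

## Alternatives that were turned down

Alternative 1: Ring A would be built from two acyclic three-carbon pieces by cutting C1–C2 and C4–C5. In the forward direction the bis-silyl dienol ether 1-methoxy-1,3-bis(trimethylsilyloxy)penta-1,3-diene A1 and the masked keto aldehyde 3,3-dimethoxy-1-(4-methoxyphenyl)propan-1-one A2 would be joined by a Lewis acid in a formal [3+3] cyclization. The methyl-bearing terminus of A1 would attack the acetal carbon and its central carbon the aryl ketone, and aromatization would give methyl 2-hydroxy-6-(4-methoxyphenyl)-3-methylbenzoate A3.
- For it: all four substituents of ring A are placed in one step from non-aromatic material, with regiochemistry set by the different electrophilicity of acetal and ketone. The hydroxyl on C6 can be turned into a sulfonate and coupled with an arylacetylene, so the complete alkyne arrives in one ordinary coupling.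
- Against it: C5 arrives as an ester wedged between ring B and the C6 substituent. It must be converted into a carbon bearing two different aryl groups, which needs two successive aryl-metal additions with a clean stop at the ketone, at a carbonyl twisted out of the ring plane. Over-addition or no addition are both likely. The diene A1 needs two silylations and is moisture-sensitive, and the sequence after A3 is longer than the sequence after 13.
- Comparison: this alternative is stronger on the construction of ring A and on the alkyne, which needs no lactol homologation. The chosen route offers instead that the two aryl groups of the methide carbon are never introduced by nucleophilic addition to a crowded carbonyl: one comes with 2 and the other by capture of a cation.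

Alternative 2: The C5–benzoyl bond and the C6–alkyne bond would be formed on an existing arene in one three-component operation. 4-Chloro-2-iodotoluene A4, benzoic anhydride A5 and 4-ethynylanisole A6 would react under palladium–phosphine catalysis with a strained bicyclic alkene as relay and a carbonate base. The sequence is ortho C–H acylation through a palladacycle, then alkynylation at the former iodide carbon, to give [6-chloro-2-[(4-methoxyphenyl)ethynyl]-3-methylphenyl](phenyl)methanone A7.
- For it: A7 is reached in one step from cheap material. Coupling with 7 at the chloride, addition of an aryl-metal that carries ring D, and ether cleavage would finish the target in about four steps.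
- Against it: the C–H to be acylated lies between iodine and chlorine, so the palladacycle must form at a position with a neighbor on the far side. The alkyne can couple directly at the iodide before the relay alkene has inserted. The final carbinol must then be made by adding an aryl-metal to a ketone flanked by chlorine or ring B and by the alkyne, and the resulting alkoxide sits next to that alkyne.
- Comparison: this alternative is clearly stronger in step economy. The chosen route offers two-component steps throughout and positional control that follows from the halogen pattern of 1 rather than from the order of events in a catalytic cycle, and the alkyne never meets an organometallic reagent.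

Alternative 3: The C4–ring B bond and the C5–carbinol carbon bond would be formed together across an aryne. 4-Fluoro-2-[(4-methoxyphenyl)ethynyl]-1-methylbenzene A8 would be lithiated at the C–H between fluorine and the alkynyl group and lose fluoride to give the aryne 3-[(4-methoxyphenyl)ethynyl]-4-methyl-1,2-didehydrobenzene A9. 4-Methoxyphenylmagnesium bromide A10 would add at C4, and the arylmagnesium formed at C5 would add to 4-methoxybenzophenone A11. The product would be [6-(4-methoxyphenyl)-2-[(4-methoxyphenyl)ethynyl]-3-methylphenyl](4-methoxyphenyl)(phenyl)methanol A12 (racemate, one enantiomer drawn).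
- For it: the complete carbon skeleton is assembled in one flask, only an ether cleavage with dehydration remains, and the inductive effect of the alkynyl group should direct the aryl nucleophile to the distal aryne carbon as required.
- Against it: the base must not add to the diarylalkyne of A8, and the aryne A9 must be taken up by A10 faster than by the amide base. The arylmagnesium at C5, flanked by ring B and the alkyne, must add to the diaryl ketone A11, where electron transfer and simple protonation compete. Unreacted A10 also consumes A11.
- Comparison: this is the shortest and most convergent plan and is stronger than the chosen route on both counts. The chosen route offers that its single risky bond formation is a cation capture of a classical type, that no doubly flanked carbanion has to add to a diaryl ketone, and that each bond is made in a separate step that can be checked.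

Key step: step 5

Remark: every chiral intermediate is racemic and is drawn as one enantiomer; the only stereocenter that is carried (the future methide carbon) becomes planar in step 10, so no stereocontrol is attempted.

## Route

Step 1
Reactants: 1 2-bromo-4-chlorotoluene; 2 benzaldehyde
Product: 4 (2-bromo-6-chloro-3-methylphenyl)(phenyl)methanol (racemic), via aryllithium 3 (not isolated)
Conditions: LiN(iPr)2, THF, −78 °C; then PhCHO, −78 → 0 °C; aq. NH4Cl
Reagents that add atoms: none
Why: The C–H between bromine and chlorine of 1 is the most acidic ring position, so lithium diisopropylamide at −78 °C should give aryllithium 3 (directed ortho-lithiation of a 1,3-dihaloarene), which does not lose lithium halide at this temperature and adds to 2. The carbinol stereocenter forms without control, so 4 is racemic.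

Step 2
Reactants: 4 (2-bromo-6-chloro-3-methylphenyl)(phenyl)methanol
Product: 6 4-chloro-7-methyl-3-phenylisobenzofuran-1(3H)-one (racemic), via hydroxy acid 5 (not isolated)
Conditions: n-BuLi (2.2 equiv), THF, −78 °C; CO2, −78 °C → rt; 2 M HCl
Reagents that add atoms: carbon dioxide, O=C=O
Why: After deprotonation of the hydroxyl, bromine–lithium exchange is fast at −78 °C while the aryl chloride is inert; the new aryllithium is meta to chlorine, so it cannot form an aryne, and it is carboxylated. On acidification hydroxy acid 5 should lactonize spontaneously to the five-membered phthalide (Parham-type exchange and carboxylation).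

Step 3
Reactants: 6 4-chloro-7-methyl-3-phenylisobenzofuran-1(3H)-one; 7 4-methoxyphenylboronic acid
Product: 8 4-(4-methoxyphenyl)-7-methyl-3-phenylisobenzofuran-1(3H)-one (racemic)
Conditions: Pd(OAc)2 (2 mol%), SPhos (4 mol%), K3PO4, toluene/H2O, 100 °C, degassed; then dil. HCl
Reagents that add atoms: none
Why: Suzuki–Miyaura coupling of an aryl chloride, for which an electron-rich dialkylbiarylphosphine on palladium is the standard catalyst; the chloride at C4 is the only halogen left. Any lactone opened by the aqueous base recloses on acidification.

Step 4
Reactants: 8 4-(4-methoxyphenyl)-7-methyl-3-phenylisobenzofuran-1(3H)-one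
Product: 10 2-benzoyl-3-(4-methoxyphenyl)-6-methylbenzoic acid, via hydroxy carboxylate 9 (not isolated)
Conditions: aq. NaOH, dioxane, 80 °C; then KMnO4, 0 °C → rt; filtration, aq. HCl
Reagents that add atoms: sodium hydroxide, [Na+].[OH-]
Why: Saponification opens the lactone to the benzhydrol carboxylate 9, whose carbinol C–H should be oxidized by cold alkaline permanganate much faster than the ring A methyl group or the arenes (classical oxidation of a 3-arylphthalide to a 2-aroylbenzoic acid). The racemic stereocenter disappears in this step.

Step 5
Reactants: 10 2-benzoyl-3-(4-methoxyphenyl)-6-methylbenzoic acid; 11 phenol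
Product: 13 3-(4-hydroxyphenyl)-4-(4-methoxyphenyl)-7-methyl-3-phenylisobenzofuran-1(3H)-one (racemic), via pseudo-acid 12 (not isolated)
Conditions: PhOH (5 equiv), MeSO3H, 50 °C
Reagents that add atoms: none
Why: This is a phenolphthalein-type condensation of a 2-aroylbenzoic acid with a phenol, that is, a Friedel–Crafts hydroxyarylation of a pseudo-acid. In MeSO3H the carboxyl oxygen of 10 adds to the protonated ketone (5-exo-trig), which closes the lactone ring and gives pseudo-acid 12; loss of its hydroxyl as water leaves a 3-phenylphthalidyl cation stabilized by ring E, ring A and the ring oxygen. Phenol 11 attacks this cation through its para carbon and rearomatizes, which forms the bond between the future methide carbon and ring D. The new quaternary stereocenter at C3 comes from a planar cation and achiral partners, so 13 is necessarily racemic; this has no consequence because the carbon becomes sp2 in step 10. Para attack is expected because the tertiary cation, flanked by ring B on C4, cannot easily reach the ortho carbons of phenol, and reversible O-attack to a pseudo-ester drains into the C-arylated product. Ring B should not compete: with the lactone in place, closure onto its ortho carbon would fuse a second five-membered ring onto the same three adjacent ring A carbons, and in the open keto form the electrophile is only a protonated ketone facing a ring B carbon that is meta to the methoxy group; the excess of phenol suppresses intermolecular attack by ring B or by the product. Cyclization of the carboxyl group onto ring E to an anthraquinone needs hotter and stronger acid than is used here. No alkyne is present during this cationic step, because its first carbon is still the lactone carbonyl.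

Step 6
Reactants: 13 3-(4-hydroxyphenyl)-4-(4-methoxyphenyl)-7-methyl-3-phenylisobenzofuran-1(3H)-one
Product: 14 3,4-bis(4-methoxyphenyl)-7-methyl-3-phenylisobenzofuran-1(3H)-one (racemic)
Conditions: MeI, K2CO3, acetone, 40 °C
Reagents that add atoms: iodomethane, CI
Why: Williamson O-methylation of the phenoxide; the lactone has no acidic hydrogen and should survive carbonate base. The cap keeps the para-oxygen from expelling the benzylic oxygen (premature quinone methide formation) in steps 7 to 9.

Step 7
Reactants: 14 3,4-bis(4-methoxyphenyl)-7-methyl-3-phenylisobenzofuran-1(3H)-one
Product: 15 3,4-bis(4-methoxyphenyl)-7-methyl-3-phenyl-1,3-dihydroisobenzofuran-1-ol (racemic at C3; both epimers at C1)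
Conditions: iBu2AlH (1.3 equiv), CH2Cl2, −78 °C; aq. potassium sodium tartrate
Reagents that add atoms: none
Why: Partial reduction of a lactone to the lactol, which stops because the aluminium hemiacetal is stable at −78 °C. The hemiacetal center forms as a mixture of epimers, which does not matter because it is destroyed in step 8.

Step 8
Reactants: 15 3,4-bis(4-methoxyphenyl)-7-methyl-3-phenyl-1,3-dihydroisobenzofuran-1-ol
Product: 17 [2-ethynyl-6-(4-methoxyphenyl)-3-methylphenyl](4-methoxyphenyl)(phenyl)methanol (racemic), via hydroxy aldehyde 16 (not isolated)
Conditions: dimethyl (1-diazo-2-oxopropyl)phosphonate (2.5 equiv), K2CO3, MeOH/THF, 0 °C → rt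
Reagents that add atoms: dimethyl (1-diazo-2-oxopropyl)phosphonate, COP(=O)(OC)C(=[N+]=[N-])C(C)=O
Why: Ohira–Bestmann (Seyferth–Gilbert) homologation, which is known for lactols: under carbonate in methanol 15 equilibrates with hydroxy aldehyde 16, helped by the relatively stabilized triarylmethoxide, and 16 is trapped irreversibly by the diazomethylphosphonate anion. Loss of dimethyl phosphate and N2 followed by a 1,2-hydrogen shift should give the terminal alkyne and unveil the carbinol at the same time.

Step 9
Reactants: 17 [2-ethynyl-6-(4-methoxyphenyl)-3-methylphenyl](4-methoxyphenyl)(phenyl)methanol; 18 4-iodophenol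
Product: 19 4-[[2-[hydroxy(4-methoxyphenyl)(phenyl)methyl]-3-(4-methoxyphenyl)-6-methylphenyl]ethynyl]phenol (racemic)
Conditions: PdCl2(PPh3)2 (3 mol%), CuI (5 mol%), Et3N/THF, rt → 40 °C, degassed
Reagents that add atoms: none
Why: Sonogashira coupling of a terminal alkyne with an aryl iodide near room temperature; the alkyne terminus is unhindered, and a free phenol and a hindered tertiary alcohol are tolerated under these conditions.

Step 10
Reactants: 19 4-[[2-[hydroxy(4-methoxyphenyl)(phenyl)methyl]-3-(4-methoxyphenyl)-6-methylphenyl]ethynyl]phenol
Product: 20 selaginellin A, 4-[[2-[(4-hydroxyphenyl)ethynyl]-6-(4-hydroxyphenyl)-3-methylphenyl](phenyl)methylidene]cyclohexa-2,5-dien-1-one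
Conditions: BBr3 (8 equiv), CH2Cl2, −78 °C → rt; then H2O, 0 °C
Reagents that add atoms: none
Why: BBr3 should ionize the tertiary carbinol to a triaryl cation whose charge is shared by the ring D methoxy oxygen; bromide removes that methyl group and gives the quinone methide directly, the ring B ether is cleaved in the usual way, and hydrolysis frees the phenols (Lewis acid ether cleavage with dehydration of a 4-oxygenated triarylcarbinol to a fuchsone). Ring D is symmetrical, so no double-bond isomers arise and the product is achiral.

## Compound list

1 | 2-bromo-4-chlorotoluene | Cc1ccc(Cl)cc1Br | starting material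
2 | benzaldehyde | O=Cc1ccccc1 | starting material
3 | (2-bromo-6-chloro-3-methylphenyl)lithium | [Li]c1c(Cl)ccc(C)c1Br | intermediate
4 | (2-bromo-6-chloro-3-methylphenyl)(phenyl)methanol (racemate, one enantiomer drawn) | O[C@H](c1ccccc1)c1c(Cl)ccc(C)c1Br | intermediate
5 | 3-chloro-2-[hydroxy(phenyl)methyl]-6-methylbenzoic acid (racemate, one enantiomer drawn) | O[C@H](c1ccccc1)c1c(Cl)ccc(C)c1C(=O)O | intermediate
6 | 4-chloro-7-methyl-3-phenylisobenzofuran-1(3H)-one (racemate, one enantiomer drawn) | O=C1O[C@H](c2ccccc2)c2c(Cl)ccc(C)c12 | intermediate
7 | 4-methoxyphenylboronic acid | COc1ccc(cc1)B(O)O | starting material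
8 | 4-(4-methoxyphenyl)-7-methyl-3-phenylisobenzofuran-1(3H)-one (racemate, one enantiomer drawn) | O=C1O[C@H](c2ccccc2)c2c(-c3ccc(OC)cc3)ccc(C)c12 | intermediate
9 | sodium 2-[hydroxy(phenyl)methyl]-3-(4-methoxyphenyl)-6-methylbenzoate (racemate, one enantiomer drawn) | [Na+].O[C@H](c1ccccc1)c1c(-c2ccc(OC)cc2)ccc(C)c1C(=O)[O-] | intermediate
10 | 2-benzoyl-3-(4-methoxyphenyl)-6-methylbenzoic acid | Cc1ccc(-c2ccc(OC)cc2)c(C(=O)c2ccccc2)c1C(=O)O | intermediate
11 | phenol | Oc1ccccc1 | starting material
12 | 3-hydroxy-4-(4-methoxyphenyl)-7-methyl-3-phenylisobenzofuran-1(3H)-one (racemate, one enantiomer drawn) | O=C1O[C@@](O)(c2ccccc2)c2c1c(C)ccc2-c1ccc(OC)cc1 | intermediate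
13 | 3-(4-hydroxyphenyl)-4-(4-methoxyphenyl)-7-methyl-3-phenylisobenzofuran-1(3H)-one (racemate, one enantiomer drawn) | O=C1O[C@](c2ccccc2)(c2ccc(O)cc2)c2c1c(C)ccc2-c1ccc(OC)cc1 | intermediate
14 | 3,4-bis(4-methoxyphenyl)-7-methyl-3-phenylisobenzofuran-1(3H)-one (racemate, one enantiomer drawn) | O=C1O[C@](c2ccccc2)(c2ccc(OC)cc2)c2c1c(C)ccc2-c1ccc(OC)cc1 | intermediate
15 | 3,4-bis(4-methoxyphenyl)-7-methyl-3-phenyl-1,3-dihydroisobenzofuran-1-ol (racemic at C3, one enantiomer drawn; both epimers at C1) | OC1O[C@](c2ccccc2)(c2ccc(OC)cc2)c2c1c(C)ccc2-c1ccc(OC)cc1 | intermediate
16 | 2-[hydroxy(4-methoxyphenyl)(phenyl)methyl]-3-(4-methoxyphenyl)-6-methylbenzaldehyde (racemate, one enantiomer drawn) | O[C@](c1ccccc1)(c1ccc(OC)cc1)c1c(C=O)c(C)ccc1-c1ccc(OC)cc1 | intermediate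
17 | [2-ethynyl-6-(4-methoxyphenyl)-3-methylphenyl](4-methoxyphenyl)(phenyl)methanol (racemate, one enantiomer drawn) | O[C@](c1ccccc1)(c1ccc(OC)cc1)c1c(C#C)c(C)ccc1-c1ccc(OC)cc1 | intermediate
18 | 4-iodophenol | Oc1ccc(I)cc1 | starting material
19 | 4-[[2-[hydroxy(4-methoxyphenyl)(phenyl)methyl]-3-(4-methoxyphenyl)-6-methylphenyl]ethynyl]phenol (racemate, one enantiomer drawn) | O[C@](c1ccccc1)(c1ccc(OC)cc1)c1c(C#Cc2ccc(O)cc2)c(C)ccc1-c1ccc(OC)cc1 | intermediate
20 | selaginellin A | Cc1ccc(-c2ccc(O)cc2)c(C(=C2C=CC(=O)C=C2)c2ccccc2)c1C#Cc1ccc(O)cc1 | target

## Step count and least certain steps

Total: 10 steps. Longest linear sequence: 10 steps, from 1 to 20; the partners 2, 7, 11 and 18 are commercial.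

Step 5 (key step). The likeliest failure is slow capture of the crowded cation, which would let slower processes take over: ionization of the doubly ortho-substituted carboxyl group to an acylium ion that acylates phenol or ring E, attack at an ortho carbon of phenol, or attack of a second cation on the product phenol. The fallback separates ionization from the choice of nucleophile. Keto acid 10 is converted with SOCl2 into the pseudo-acid chloride 3-chloro-4-(4-methoxyphenyl)-7-methyl-3-phenylisobenzofuran-1(3H)-one F1. Ionization of F1 with SnCl4 in CH2Cl2 at −20 °C in the presence of anisole, a known Friedel–Crafts route to 3,3-diarylphthalides, gives the methyl ether 14 directly. The route is rejoined at 14 and step 6 is not needed.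

Step 8. The lactol may open only slowly because two aryl groups on the carbinol carbon favor the closed form, and under prolonged base the tertiary alkoxide may add to the newly formed alkyne. The fallback is a Corey–Fuchs sequence from lactol 15. Dibromo-olefination with PPh3 and CBr4 in CH2Cl2 gives [2-(2,2-dibromoethenyl)-6-(4-methoxyphenyl)-3-methylphenyl](4-methoxyphenyl)(phenyl)methanol F2, which cannot reclose. Treatment with n-BuLi (3.3 equiv) in THF at −78 °C then causes exchange, loss of bromide and 1,2-shift. The alkyne is kept as its lithium acetylide beside the lithium alkoxide until the cold quench, so no addition across it can take place, and the route is rejoined at 17.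

Step 10. Once the carbinol is ionized, the cation may be diverted before the ring D ether is cleaved. The possible diversions are Friedel–Crafts closure onto ring B, addition of hydrogen bromide or of the boron halide across the electron-rich alkyne, and attack of oxygen on the acid-activated alkyne. The fallback removes the methyl groups by a nucleophilic mechanism that generates no cation. From 19, NaSEt in DMF at 120 °C cleaves both aryl methyl ethers by SN2 attack on methyl and gives 4-[[2-[hydroxy(4-hydroxyphenyl)(phenyl)methyl]-3-(4-hydroxyphenyl)-6-methylphenyl]ethynyl]phenol F3. The thiolate is too weak a base to deprotonate the carbinol, and the phenoxide-bearing alkyne is a poor acceptor. Mild acidification (acetic acid or a trace of TsOH in CH2Cl2) then dehydrates F3 to 20.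

Step 9. Copper or divalent palladium may activate the alkyne toward attack by the neighboring tertiary hydroxyl (cycloisomerization), and oxidative homocoupling of the alkyne is possible. The fallback is a copper-free and amine-free Negishi coupling. From 17, double deprotonation with n-BuLi (2.1 equiv) and transmetalation with ZnCl2 is followed by Pd(PPh3)4-catalyzed coupling with tert-butyl(4-iodophenoxy)dimethylsilane. This gives [2-[[4-(tert-butyldimethylsilyloxy)phenyl]ethynyl]-6-(4-methoxyphenyl)-3-methylphenyl](4-methoxyphenyl)(phenyl)methanol F4, and Bu4NF in THF removes the silyl group to return to 19.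

Step 4. Opening of the hindered lactone may be incomplete, and permanganate may begin to attack the ring A methyl group or the electron-rich ring B, which would cause under-oxidation or over-oxidation. The fallback reaches the ketone oxidation level before the carboxyl group is introduced. From 4, oxidation with Dess–Martin periodinane gives (2-bromo-6-chloro-3-methylphenyl)(phenyl)methanone F5. Palladium-catalyzed hydroxycarbonylation of the bromide (Pd(OAc)2, Xantphos, CO 1 atm, K2CO3, dioxane/H2O, 100 °C) gives 2-benzoyl-3-chloro-6-methylbenzoic acid F6. Suzuki–Miyaura coupling of F6 with 7 under the conditions of step 3 returns to 10.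

## Further compounds

F1 | step 5 | 3-chloro-4-(4-methoxyphenyl)-7-methyl-3-phenylisobenzofuran-1(3H)-one (racemate, one enantiomer drawn) | O=C1O[C@](Cl)(c2ccccc2)c2c1c(C)ccc2-c1ccc(OC)cc1
F2 | step 8 | [2-(2,2-dibromoethenyl)-6-(4-methoxyphenyl)-3-methylphenyl](4-methoxyphenyl)(phenyl)methanol (racemate, one enantiomer drawn) | O[C@](c1ccccc1)(c1ccc(OC)cc1)c1c(C=C(Br)Br)c(C)ccc1-c1ccc(OC)cc1
F3 | step 10 | 4-[[2-[hydroxy(4-hydroxyphenyl)(phenyl)methyl]-3-(4-hydroxyphenyl)-6-methylphenyl]ethynyl]phenol (racemate, one enantiomer drawn) | O[C@](c1ccccc1)(c1ccc(O)cc1)c1c(C#Cc2ccc(O)cc2)c(C)ccc1-c1ccc(O)cc1
F4 | step 9 | [2-[[4-(tert-butyldimethylsilyloxy)phenyl]ethynyl]-6-(4-methoxyphenyl)-3-methylphenyl](4-methoxyphenyl)(phenyl)methanol (racemate, one enantiomer drawn) | O[C@](c1ccccc1)(c1ccc(OC)cc1)c1c(C#Cc2ccc(O[Si](C)(C)C(C)(C)C)cc2)c(C)ccc1-c1ccc(OC)cc1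
F5 | step 4 | (2-bromo-6-chloro-3-methylphenyl)(phenyl)methanone | O=C(c1ccccc1)c1c(Cl)ccc(C)c1Br
F6 | step 4 | 2-benzoyl-3-chloro-6-methylbenzoic acid | Cc1ccc(Cl)c(C(=O)c2ccccc2)c1C(=O)O
A1 | alternative 1 | 1-methoxy-1,3-bis(trimethylsilyloxy)penta-1,3-diene | COC(O[Si](C)(C)C)=CC(O[Si](C)(C)C)=CC
A2 | alternative 1 | 3,3-dimethoxy-1-(4-methoxyphenyl)propan-1-one | COC(OC)CC(=O)c1ccc(OC)cc1
A3 | alternative 1 | methyl 2-hydroxy-6-(4-methoxyphenyl)-3-methylbenzoate | COC(=O)c1c(O)c(C)ccc1-c1ccc(OC)cc1
A4 | alternative 2 | 4-chloro-2-iodotoluene | Cc1ccc(Cl)cc1I
A5 | alternative 2 | benzoic anhydride | O=C(OC(=O)c1ccccc1)c1ccccc1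
A6 | alternative 2 | 4-ethynylanisole | C#Cc1ccc(OC)cc1
A7 | alternative 2 | [6-chloro-2-[(4-methoxyphenyl)ethynyl]-3-methylphenyl](phenyl)methanone | COc1ccc(cc1)C#Cc1c(C)ccc(Cl)c1C(=O)c1ccccc1
A8 | alternative 3 | 4-fluoro-2-[(4-methoxyphenyl)ethynyl]-1-methylbenzene | Cc1ccc(F)cc1C#Cc1ccc(OC)cc1
A9 | alternative 3 | 3-[(4-methoxyphenyl)ethynyl]-4-methyl-1,2-didehydrobenzene | CC1=C(C#Cc2ccc(OC)cc2)C#CC=C1
A10 | alternative 3 | 4-methoxyphenylmagnesium bromide | COc1ccc([Mg]Br)cc1
A11 | alternative 3 | 4-methoxybenzophenone | COc1ccc(cc1)C(=O)c1ccccc1
A12 | alternative 3 | [6-(4-methoxyphenyl)-2-[(4-methoxyphenyl)ethynyl]-3-methylphenyl](4-methoxyphenyl)(phenyl)methanol (racemate, one enantiomer drawn) | COc1ccc(cc1)C#Cc1c(C)ccc(-c2ccc(OC)cc2)c1[C@](O)(c1ccccc1)c1ccc(OC)cc1
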